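The ring-fusion bond C-4a–C-8a (octahydronaphthalene locants of the target) is the central σ-bond of a 1,5-diene made of the ring-A olefin C-3=C-4 and the C-7/C-8 enolate of ring B. The cis-decalin is therefore planned as the product of an anionic oxy-Cope shift that sacrifices a temporary C-3–C-7 bond. The precursor is a Diels–Alder-built 2-methylcyclohexenone (C-7, C-8, C-8a, C-1, C-2, C-3) carrying a (Z)-4-iodobutenyl arm on C-3. Iodine–lithium exchange closes C-6 onto the C-7 carbonyl; the cis-fused bicyclic alkoxide then rearranges, cutting C-3–C-7 and forming C-4a–C-8a, so both rings arise with the ring-A stereocentres relayed from the cyclohexenone.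

Key step: step 9

Remark: 4, 8 and 20 are taken as catalogue compounds; locants are those of the target (C-1 bears the dienoic acid chain, C-2 the butenyl group, C-7 the sulfate oxygen, C-8 the ring-B methyl group).

Step 1
Reactants: 1 (2E)-2-methylbut-2-enal; 2 2-(triphenylphosphoranylidene)propanal
Product: 3 (2E,4E)-2,4-dimethylhexa-2,4-dienal
Conditions: toluene, 90 °C
Reagents that add atoms: none
Why: Wittig olefination with a stabilised ylide should give the (E)-trisubstituted enal and leave the existing (E)-olefin untouched.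

Step 2
Reactants: 4 3-[(tert-butyldiphenylsilyl)oxy]propanal; 2 2-(triphenylphosphoranylidene)propanal
Product: 5 (2E)-5-[(tert-butyldiphenylsilyl)oxy]-2-methylpent-2-enal
Conditions: CH2Cl2, 23 °C
Reagents that add atoms: none
Why: Wittig olefination with the same stabilised ylide should give the (E)-2-methyl enal.

Step 3
Reactants: 5 (2E)-5-[(tert-butyldiphenylsilyl)oxy]-2-methylpent-2-enal
Product: 6 (1E,3E)-5-[(tert-butyldiphenylsilyl)oxy]-2-methyl-1-[(triethylsilyl)oxy]penta-1,3-diene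
Conditions: Et3SiOTf, Et3N, Et2O, 0 °C
Reagents that add atoms: triethylsilyl trifluoromethanesulfonate, CC[Si](CC)(CC)OS(=O)(=O)C(F)(F)F
Why: Soft γ-enolisation with O-silylation (vinylogous silyl enol ether formation) from the s-trans enal should give the (1E,3E)-dienol ether.

Step 4
Reactants: 3 (2E,4E)-2,4-dimethylhexa-2,4-dienal; 6 (1E,3E)-5-[(tert-butyldiphenylsilyl)oxy]-2-methyl-1-[(triethylsilyl)oxy]penta-1,3-diene
Product: 7 (1S,2R,5S,6S)-5-{[(tert-butyldiphenylsilyl)oxy]methyl}-1,3-dimethyl-6-[(2E)-but-2-en-2-yl]-2-[(triethylsilyl)oxy]cyclohex-3-ene-1-carbaldehyde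
Conditions: (S)-B-(2-methylphenyl)oxazaborolidine from (S)-α,α-diphenylprolinol, activated with HNTf2 (20 mol %), CH2Cl2, −78 to −40 °C (the antipodal catalyst is used if the sense of induction requires it)
Reagents that add atoms: none
Why: Catalytic enantioselective Diels–Alder reaction of an α-substituted enal: the silyloxy terminus bonds to the formyl-bearing carbon ("ortho" rule); the (E,E)-diene and (E)-dienophile fix formyl trans to butenyl, and the endo transition state (formyl under the diene, butenyl exo) puts the butenyl group trans to the C-1 side chain and the formyl group cis to it; the chiral boron cation selects the enal face and so the absolute configuration.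

Step 5
Reactants: 7 (1S,2R,5S,6S)-5-{[(tert-butyldiphenylsilyl)oxy]methyl}-1,3-dimethyl-6-[(2E)-but-2-en-2-yl]-2-[(triethylsilyl)oxy]cyclohex-3-ene-1-carbaldehyde; 8 [3-(tert-butyldimethylsilyloxy)propyl]triphenylphosphonium bromide
Product: 9 tert-butyl({(3Z)-4-[(1S,2R,5S,6S)-5-{[(tert-butyldiphenylsilyl)oxy]methyl}-1,3-dimethyl-6-[(2E)-but-2-en-2-yl]-2-[(triethylsilyl)oxy]cyclohex-3-en-1-yl]but-3-en-1-yl}oxy)dimethylsilane
Conditions: KN(SiMe3)2, THF, −78 to 0 °C
Reagents that add atoms: none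
Why: Salt-free Wittig reaction of a non-stabilised ylide with a hindered, non-enolisable aldehyde should give the (Z)-olefin, which the later ring closure requires.

Step 6
Reactants: 9 tert-butyl({(3Z)-4-[(1S,2R,5S,6S)-5-{[(tert-butyldiphenylsilyl)oxy]methyl}-1,3-dimethyl-6-[(2E)-but-2-en-2-yl]-2-[(triethylsilyl)oxy]cyclohex-3-en-1-yl]but-3-en-1-yl}oxy)dimethylsilane
Product: 10 (1R,4S,5S,6S)-4-{[(tert-butyldiphenylsilyl)oxy]methyl}-6-[(1Z)-4-hydroxybut-1-en-1-yl]-2,6-dimethyl-5-[(2E)-but-2-en-2-yl]cyclohex-2-en-1-ol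
Conditions: camphorsulfonic acid (cat.), MeOH/CH2Cl2, 0 °C
Reagents that add atoms: none
Why: Acid-catalysed methanolysis should remove the triethylsilyl and the primary tert-butyldimethylsilyl ethers while the tert-butyldiphenylsilyl ether survives.

Step 7
Reactants: 10 (1R,4S,5S,6S)-4-{[(tert-butyldiphenylsilyl)oxy]methyl}-6-[(1Z)-4-hydroxybut-1-en-1-yl]-2,6-dimethyl-5-[(2E)-but-2-en-2-yl]cyclohex-2-en-1-ol
Product: 11 (1R,4S,5S,6S)-4-{[(tert-butyldiphenylsilyl)oxy]methyl}-6-[(1Z)-4-iodobut-1-en-1-yl]-2,6-dimethyl-5-[(2E)-but-2-en-2-yl]cyclohex-2-en-1-ol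
Conditions: I2, PPh3, imidazole, CH2Cl2, 0 °C
Reagents that add atoms: iodine, II
Why: Appel iodination should take the unhindered primary alcohol and leave the secondary allylic alcohol, which is flanked by a quaternary carbon.

Step 8
Reactants: 11 (1R,4S,5S,6S)-4-{[(tert-butyldiphenylsilyl)oxy]methyl}-6-[(1Z)-4-iodobut-1-en-1-yl]-2,6-dimethyl-5-[(2E)-but-2-en-2-yl]cyclohex-2-en-1-ol
Product: 12 (4S,5S,6S)-4-{[(tert-butyldiphenylsilyl)oxy]methyl}-6-[(1Z)-4-iodobut-1-en-1-yl]-2,6-dimethyl-5-[(2E)-but-2-en-2-yl]cyclohex-2-en-1-one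
Conditions: Dess–Martin periodinane, NaHCO3, CH2Cl2, 0 to 23 °C
Reagents that add atoms: none
Why: Dess–Martin oxidation of the allylic alcohol should give the enone without touching the iodide or the olefins.

Step 9
Reactants: 12 (4S,5S,6S)-4-{[(tert-butyldiphenylsilyl)oxy]methyl}-6-[(1Z)-4-iodobut-1-en-1-yl]-2,6-dimethyl-5-[(2E)-but-2-en-2-yl]cyclohex-2-en-1-one
Product: 16 (1S,4aS,7S,8S,8aR)-8-{[(tert-butyldiphenylsilyl)oxy]methyl}-1,6-dimethyl-7-[(2E)-but-2-en-2-yl]-3,4,4a,7,8,8a-hexahydronaphthalen-2(1H)-one, via alkyllithium 13 (not isolated), via cis-fused bicyclic lithium alkoxide 14 (not isolated), via potassium enolate 15 (not isolated)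
Conditions: t-BuLi (2.2 equiv), Et2O, −78 °C; then KOt-Bu, 18-crown-6, THF, −78 to 23 °C; AcOH, THF, −78 °C
Reagents that add atoms: none
Why: Proposed new method: iodine–lithium exchange gives alkyllithium 13, which adds to the C-7 ketone to give the cis-fused alkoxide 14; as the potassium alkoxide, its 3-oxido-1,5-diene C-8a=C-8–C-7(O−)–C-3–C-4=C-4a should undergo a [3,3] shift (or the equivalent tethered allyl anion/enone recombination across the ten-carbon periphery) that breaks C-3–C-7 and forms C-4a–C-8a, giving enolate 15. The closest known chemistry is the tandem carbonyl addition/anionic oxy-Cope rearrangement and the boat-type oxy-Cope of 2-vinylbicyclo[2.2.2]oct-5-en-2-olates; here the breaking bond is the fusion bond of a cis-bicyclo[4.4.0]deca-3,7-diene, so the shift must pass a twist-boat array in which the two termini already lie about 3 Å apart. The temporary ring (C-3, C-4, C-4a, C-5, C-6, C-7) closes by 6-exo-trig carbonyl addition, and the sigmatropic step then closes rings A and B together by the transannular-type C-4a–C-8a bond while the temporary bond opens. C-8a is set by suprafacial delivery of C-4a to the ring face that carried the arm (fixed at C-3 in step 4), C-4a by the (Z)-olefin held in the temporary ring, which in the boat array can only give the cis ring fusion, and C-8 by axial kinetic protonation of 15 anti to the pseudo-axial C-1 carbon. The step needs the cis-fused alkoxide (the trans-fused isomer holds the two allyl units anti and cannot rearrange) and a quench that does not equilibrate C-8; the short (Z)-tether, which reaches only the carbonyl face on its own side, and the cold acetic acid quench should secure both.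

Step 10
Reactants: 16 (1S,4aS,7S,8S,8aR)-8-{[(tert-butyldiphenylsilyl)oxy]methyl}-1,6-dimethyl-7-[(2E)-but-2-en-2-yl]-3,4,4a,7,8,8a-hexahydronaphthalen-2(1H)-one
Product: 17 (1S,2R,4aS,7S,8S,8aR)-8-{[(tert-butyldiphenylsilyl)oxy]methyl}-1,6-dimethyl-7-[(2E)-but-2-en-2-yl]-1,2,3,4,4a,7,8,8a-octahydronaphthalen-2-ol
Conditions: LiBH(s-Bu)3, THF, −78 °C; then H2O
Reagents that add atoms: none
Why: The bulky hydride should attack from the equatorial side of the ring-B chair, because the axial path is blocked by the 1,3-diaxial C-1 carbon; this gives the axial C-7 alcohol cis to the C-8 methyl group and removes the epimerisable ketone at once.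

Step 11
Reactants: 17 (1S,2R,4aS,7S,8S,8aR)-8-{[(tert-butyldiphenylsilyl)oxy]methyl}-1,6-dimethyl-7-[(2E)-but-2-en-2-yl]-1,2,3,4,4a,7,8,8a-octahydronaphthalen-2-ol
Product: 18 (1S,2R,4aS,7S,8S,8aR)-8-(hydroxymethyl)-1,6-dimethyl-7-[(2E)-but-2-en-2-yl]-1,2,3,4,4a,7,8,8a-octahydronaphthalen-2-ol
Conditions: Bu4NF, THF, 23 °C
Reagents that add atoms: none
Why: Fluoride cleavage of the silyl ether should free the primary alcohol; no base-sensitive stereocentre remains.

Step 12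
Reactants: 18 (1S,2R,4aS,7S,8S,8aR)-8-(hydroxymethyl)-1,6-dimethyl-7-[(2E)-but-2-en-2-yl]-1,2,3,4,4a,7,8,8a-octahydronaphthalen-2-ol
Product: 19 (1S,2S,4aS,7R,8S,8aS)-2-[(2E)-but-2-en-2-yl]-7-hydroxy-3,8-dimethyl-1,2,4a,5,6,7,8,8a-octahydronaphthalene-1-carbaldehyde
Conditions: TEMPO (cat.), PhI(OAc)2, CH2Cl2, 23 °C
Reagents that add atoms: none
Why: Oxoammonium oxidation should select the primary alcohol over the hindered axial secondary one; the formyl group is equatorial on ring A and points away from the C-7 hydroxyl, so lactol formation and over-oxidation should be slow.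

Step 13
Reactants: 19 (1S,2S,4aS,7R,8S,8aS)-2-[(2E)-but-2-en-2-yl]-7-hydroxy-3,8-dimethyl-1,2,4a,5,6,7,8,8a-octahydronaphthalene-1-carbaldehyde; 20 ethyl (2E)-4-(diethoxyphosphoryl)but-2-enoate
Product: 21 ethyl (2E,4E)-5-[(1S,2S,4aS,7R,8S,8aR)-2-[(2E)-but-2-en-2-yl]-7-hydroxy-3,8-dimethyl-1,2,4a,5,6,7,8,8a-octahydronaphthalen-1-yl]penta-2,4-dienoate
Conditions: LiN(SiMe3)2, THF, −78 to 0 °C
Reagents that add atoms: none
Why: Vinylogous Horner–Wadsworth–Emmons olefination should give the (2E,4E)-dienoate; the C-1 centre is already in its more stable equatorial arrangement, trans to both neighbours.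

Step 14
Reactants: 21 ethyl (2E,4E)-5-[(1S,2S,4aS,7R,8S,8aR)-2-[(2E)-but-2-en-2-yl]-7-hydroxy-3,8-dimethyl-1,2,4a,5,6,7,8,8a-octahydronaphthalen-1-yl]penta-2,4-dienoate
Product: 22 (2E,4E)-5-[(1S,2S,4aS,7R,8S,8aR)-2-[(2E)-but-2-en-2-yl]-7-hydroxy-3,8-dimethyl-1,2,4a,5,6,7,8,8a-octahydronaphthalen-1-yl]penta-2,4-dienoic acid
Conditions: LiOH, THF/MeOH/H2O, 23 °C; then 1 M HCl
Reagents that add atoms: water, O
Why: Saponification of the ethyl ester; no stereocentre is at risk.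

Step 15
Reactants: 22 (2E,4E)-5-[(1S,2S,4aS,7R,8S,8aR)-2-[(2E)-but-2-en-2-yl]-7-hydroxy-3,8-dimethyl-1,2,4a,5,6,7,8,8a-octahydronaphthalen-1-yl]penta-2,4-dienoic acid
Product: 23 CNP0450810.8, (2E,4E)-5-[(1S,2S,4aS,7R,8S,8aR)-2-[(2E)-but-2-en-2-yl]-3,8-dimethyl-7-(sulfooxy)-1,2,4a,5,6,7,8,8a-octahydronaphthalen-1-yl]penta-2,4-dienoic acid
Conditions: SO3·pyridine, pyridine, 40 °C; aqueous NaHCO3; H+ ion-exchange resin, 0 °C
Reagents that add atoms: sulfur trioxide–pyridine complex, O=S(=O)=O.c1ccncc1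
Why: O-Sulfation of the secondary alcohol with retention at C-7; the mixed anhydride formed at the carboxyl group should hydrolyse in the bicarbonate work-up, and the resin should give the free acid.

Compound list
1 | (2E)-2-methylbut-2-enal | C/C=C(\C)C=O | starting material
2 | 2-(triphenylphosphoranylidene)propanal | CC(C=O)=P(c1ccccc1)(c1ccccc1)c1ccccc1 | starting material
3 | (2E,4E)-2,4-dimethylhexa-2,4-dienal | C/C=C(\C)/C=C(\C)C=O | intermediate
4 | 3-[(tert-butyldiphenylsilyl)oxy]propanal | O=CCCO[Si](c1ccccc1)(c1ccccc1)C(C)(C)C | starting material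
5 | (2E)-5-[(tert-butyldiphenylsilyl)oxy]-2-methylpent-2-enal | O=C/C(C)=C/CCO[Si](c1ccccc1)(c1ccccc1)C(C)(C)C | intermediate
6 | (1E,3E)-5-[(tert-butyldiphenylsilyl)oxy]-2-methyl-1-[(triethylsilyl)oxy]penta-1,3-diene | CC[Si](CC)(CC)O/C=C(C)/C=C/CO[Si](c1ccccc1)(c1ccccc1)C(C)(C)C | intermediate
7 | (1S,2R,5S,6S)-5-{[(tert-butyldiphenylsilyl)oxy]methyl}-1,3-dimethyl-6-[(2E)-but-2-en-2-yl]-2-[(triethylsilyl)oxy]cyclohex-3-ene-1-carbaldehyde | CC[Si](CC)(CC)O[C@@H]1C(C)=C[C@H](CO[Si](c2ccccc2)(c2ccccc2)C(C)(C)C)[C@@H](/C(C)=C/C)[C@]1(C)C=O | intermediate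
8 | [3-(tert-butyldimethylsilyloxy)propyl]triphenylphosphonium bromide | CC(C)(C)[Si](C)(C)OCCC[P+](c1ccccc1)(c1ccccc1)c1ccccc1.[Br-] | starting material
9 | tert-butyl({(3Z)-4-[(1S,2R,5S,6S)-5-{[(tert-butyldiphenylsilyl)oxy]methyl}-1,3-dimethyl-6-[(2E)-but-2-en-2-yl]-2-[(triethylsilyl)oxy]cyclohex-3-en-1-yl]but-3-en-1-yl}oxy)dimethylsilane | CC[Si](CC)(CC)O[C@@H]1C(C)=C[C@H](CO[Si](c2ccccc2)(c2ccccc2)C(C)(C)C)[C@@H](/C(C)=C/C)[C@]1(C)/C=C\CCO[Si](C)(C)C(C)(C)C | intermediate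
10 | (1R,4S,5S,6S)-4-{[(tert-butyldiphenylsilyl)oxy]methyl}-6-[(1Z)-4-hydroxybut-1-en-1-yl]-2,6-dimethyl-5-[(2E)-but-2-en-2-yl]cyclohex-2-en-1-ol | O[C@@H]1C(C)=C[C@H](CO[Si](c2ccccc2)(c2ccccc2)C(C)(C)C)[C@@H](/C(C)=C/C)[C@]1(C)/C=C\CCO | intermediate
11 | (1R,4S,5S,6S)-4-{[(tert-butyldiphenylsilyl)oxy]methyl}-6-[(1Z)-4-iodobut-1-en-1-yl]-2,6-dimethyl-5-[(2E)-but-2-en-2-yl]cyclohex-2-en-1-ol | O[C@@H]1C(C)=C[C@H](CO[Si](c2ccccc2)(c2ccccc2)C(C)(C)C)[C@@H](/C(C)=C/C)[C@]1(C)/C=C\CCI | intermediate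
12 | (4S,5S,6S)-4-{[(tert-butyldiphenylsilyl)oxy]methyl}-6-[(1Z)-4-iodobut-1-en-1-yl]-2,6-dimethyl-5-[(2E)-but-2-en-2-yl]cyclohex-2-en-1-one | O=C1C(C)=C[C@H](CO[Si](c2ccccc2)(c2ccccc2)C(C)(C)C)[C@@H](/C(C)=C/C)[C@]1(C)/C=C\CCI | intermediate
13 | alkyllithium from 12 (lithium in place of iodine on C-6) | O=C1C(C)=C[C@H](CO[Si](c2ccccc2)(c2ccccc2)C(C)(C)C)[C@@H](/C(C)=C/C)[C@]1(C)/C=C\CC[Li] | intermediate
14 | cis-fused bicyclo[4.4.0]deca-3,7-dien-1-olate (lithium salt) with the temporary C-3–C-7 bond as ring-fusion bond; oxide and C-3 methyl cis | [Li]O[C@@]12C(C)=C[C@H](CO[Si](c3ccccc3)(c3ccccc3)C(C)(C)C)[C@@H](/C(C)=C/C)[C@]1(C)C=CCC2 | intermediate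
15 | potassium C-7/C-8 enolate of 16 | C/C=C(\C)[C@H]1C(C)=C[C@H]2CCC(O[K])=C(C)[C@H]2[C@@H]1CO[Si](c3ccccc3)(c3ccccc3)C(C)(C)C | intermediate
16 | (1S,4aS,7S,8S,8aR)-8-{[(tert-butyldiphenylsilyl)oxy]methyl}-1,6-dimethyl-7-[(2E)-but-2-en-2-yl]-3,4,4a,7,8,8a-hexahydronaphthalen-2(1H)-one | C/C=C(\C)[C@H]1C(C)=C[C@H]2CCC(=O)[C@@H](C)[C@H]2[C@@H]1CO[Si](c3ccccc3)(c3ccccc3)C(C)(C)C | intermediate
17 | (1S,2R,4aS,7S,8S,8aR)-8-{[(tert-butyldiphenylsilyl)oxy]methyl}-1,6-dimethyl-7-[(2E)-but-2-en-2-yl]-1,2,3,4,4a,7,8,8a-octahydronaphthalen-2-ol | C/C=C(\C)[C@H]1C(C)=C[C@H]2CC[C@@H](O)[C@@H](C)[C@H]2[C@@H]1CO[Si](c3ccccc3)(c3ccccc3)C(C)(C)C | intermediate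
18 | (1S,2R,4aS,7S,8S,8aR)-8-(hydroxymethyl)-1,6-dimethyl-7-[(2E)-but-2-en-2-yl]-1,2,3,4,4a,7,8,8a-octahydronaphthalen-2-ol | C/C=C(\C)[C@H]1C(C)=C[C@H]2CC[C@@H](O)[C@@H](C)[C@H]2[C@@H]1CO | intermediate
19 | (1S,2S,4aS,7R,8S,8aS)-2-[(2E)-but-2-en-2-yl]-7-hydroxy-3,8-dimethyl-1,2,4a,5,6,7,8,8a-octahydronaphthalene-1-carbaldehyde | C/C=C(\C)[C@H]1C(C)=C[C@H]2CC[C@@H](O)[C@@H](C)[C@H]2[C@@H]1C=O | intermediate
20 | ethyl (2E)-4-(diethoxyphosphoryl)but-2-enoate | CCOC(=O)/C=C/CP(=O)(OCC)OCC | starting material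
21 | ethyl (2E,4E)-5-[(1S,2S,4aS,7R,8S,8aR)-2-[(2E)-but-2-en-2-yl]-7-hydroxy-3,8-dimethyl-1,2,4a,5,6,7,8,8a-octahydronaphthalen-1-yl]penta-2,4-dienoate | C/C=C(\C)[C@H]1C(C)=C[C@H]2CC[C@@H](O)[C@@H](C)[C@H]2[C@@H]1/C=C/C=C/C(=O)OCC | intermediate
22 | (2E,4E)-5-[(1S,2S,4aS,7R,8S,8aR)-2-[(2E)-but-2-en-2-yl]-7-hydroxy-3,8-dimethyl-1,2,4a,5,6,7,8,8a-octahydronaphthalen-1-yl]penta-2,4-dienoic acid | C/C=C(\C)[C@H]1C(C)=C[C@H]2CC[C@@H](O)[C@@H](C)[C@H]2[C@@H]1/C=C/C=C/C(=O)O | intermediate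
23 | CNP0450810.8, (2E,4E)-5-[(1S,2S,4aS,7R,8S,8aR)-2-[(2E)-but-2-en-2-yl]-3,8-dimethyl-7-(sulfooxy)-1,2,4a,5,6,7,8,8a-octahydronaphthalen-1-yl]penta-2,4-dienoic acid | C/C=C(\C)[C@H]1C(C)=C[C@H]2CC[C@@H](OS(=O)(=O)O)[C@@H](C)[C@H]2[C@@H]1/C=C/C=C/C(=O)O | target

Total step count: 15. Longest linear sequence: 14 steps (steps 2 to 15).

Steps most likely to fail

Step 9. The tertiary alkoxide may not rearrange, because the breaking ring-fusion bond lies close to the nodal planes of both olefins. The carbonyl addition may also give some unreactive trans-fused alkoxide, or C-8 may equilibrate on quench. The fallback sets out from 12 and returns at 16, making the same two bonds by a radical chain built from known steps (Bu3SnH, AIBN, benzene, 80 °C, slow addition). The C-6 radical adds 6-exo to the C-7 carbonyl, and the alkoxyl radical undergoes β-scission of the C-3–C-7 bond (Dowd–Beckwith type) to a ten-membered allyl radical/enone. Transannular 6-exo conjugate addition then closes C-4a–C-8a, and hydrogen transfer to C-8 gives 16. No new isolated compound arises.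

Step 4. The silyl dienol ether may add to the activated formyl group (1,2-addition or hetero-cycloaddition) instead of the olefin. The hindered trisubstituted dienophile may also react sluggishly, or exo approach and poor facial discrimination may erode the stereochemistry. The fallback sets out from 5 and returns at 10, moving the stereocontrol to a dienyl ester auxiliary. Enolisation of 5 with KN(SiMe3)2 and acylation with (2S)-2-methoxy-2-phenylacetyl chloride would give (1E,3E)-5-[(tert-butyldiphenylsilyl)oxy]-2-methylpenta-1,3-dien-1-yl (2S)-2-methoxy-2-phenylacetate F1 (the (2R) chloride is used if the other face is needed). BF3·OEt2-promoted cycloaddition with 3 would give the mandelate analogue of 7, cycloadduct F2. Wittig reaction with 8 as in step 5 would give the (Z)-olefin F3. i-Bu2AlH at −78 °C would cleave the ester to the allylic alcohol F4, and camphorsulfonic acid in methanol would then give 10.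

Step 12. The secondary alcohol may be oxidised as well, or the hydroxy aldehyde may close to a lactol that is oxidised further to a lactone. The fallback sets out from 16 and returns at 21, oxidising before the ketone is reduced. HF·pyridine would give the hydroxy ketone (1S,4aS,7S,8S,8aR)-8-(hydroxymethyl)-1,6-dimethyl-7-[(2E)-but-2-en-2-yl]-3,4,4a,7,8,8a-hexahydronaphthalen-2(1H)-one F5. Dess–Martin oxidation would give the keto aldehyde (1S,2S,4aS,8S,8aR)-2-[(2E)-but-2-en-2-yl]-3,8-dimethyl-7-oxo-1,2,4a,5,6,7,8,8a-octahydronaphthalene-1-carbaldehyde F6. Olefination with 20 would give the keto dienoate ethyl (2E,4E)-5-[(1S,2S,4aS,8S,8aR)-2-[(2E)-but-2-en-2-yl]-3,8-dimethyl-7-oxo-1,2,4a,5,6,7,8,8a-octahydronaphthalen-1-yl]penta-2,4-dienoate F7. Its ketone would then be reduced with LiBH(s-Bu)3 at −78 °C to give 21.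

Further compounds
F0 | step 9 | none | none
F1 | step 4 | (1E,3E)-5-[(tert-butyldiphenylsilyl)oxy]-2-methylpenta-1,3-dien-1-yl (2S)-2-methoxy-2-phenylacetate | CO[C@@H](c1ccccc1)C(=O)O/C=C(C)/C=C/CO[Si](c1ccccc1)(c1ccccc1)C(C)(C)C
F2 | step 4 | (1R,4S,5S,6S)-4-{[(tert-butyldiphenylsilyl)oxy]methyl}-6-formyl-2,6-dimethyl-5-[(2E)-but-2-en-2-yl]cyclohex-2-en-1-yl (2S)-2-methoxy-2-phenylacetate | CO[C@@H](c1ccccc1)C(=O)O[C@@H]1C(C)=C[C@H](CO[Si](c2ccccc2)(c2ccccc2)C(C)(C)C)[C@@H](/C(C)=C/C)[C@]1(C)C=O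
F3 | step 4 | (1R,4S,5S,6S)-4-{[(tert-butyldiphenylsilyl)oxy]methyl}-6-[(1Z)-4-(tert-butyldimethylsilyloxy)but-1-en-1-yl]-2,6-dimethyl-5-[(2E)-but-2-en-2-yl]cyclohex-2-en-1-yl (2S)-2-methoxy-2-phenylacetate | CO[C@@H](c1ccccc1)C(=O)O[C@@H]1C(C)=C[C@H](CO[Si](c2ccccc2)(c2ccccc2)C(C)(C)C)[C@@H](/C(C)=C/C)[C@]1(C)/C=C\CCO[Si](C)(C)C(C)(C)C
F4 | step 4 | (1R,4S,5S,6S)-4-{[(tert-butyldiphenylsilyl)oxy]methyl}-6-[(1Z)-4-(tert-butyldimethylsilyloxy)but-1-en-1-yl]-2,6-dimethyl-5-[(2E)-but-2-en-2-yl]cyclohex-2-en-1-ol | O[C@@H]1C(C)=C[C@H](CO[Si](c2ccccc2)(c2ccccc2)C(C)(C)C)[C@@H](/C(C)=C/C)[C@]1(C)/C=C\CCO[Si](C)(C)C(C)(C)C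
F5 | step 12 | (1S,4aS,7S,8S,8aR)-8-(hydroxymethyl)-1,6-dimethyl-7-[(2E)-but-2-en-2-yl]-3,4,4a,7,8,8a-hexahydronaphthalen-2(1H)-one | C/C=C(\C)[C@H]1C(C)=C[C@H]2CCC(=O)[C@@H](C)[C@H]2[C@@H]1CO
F6 | step 12 | (1S,2S,4aS,8S,8aR)-2-[(2E)-but-2-en-2-yl]-3,8-dimethyl-7-oxo-1,2,4a,5,6,7,8,8a-octahydronaphthalene-1-carbaldehyde | C/C=C(\C)[C@H]1C(C)=C[C@H]2CCC(=O)[C@@H](C)[C@H]2[C@@H]1C=O
F7 | step 12 | ethyl (2E,4E)-5-[(1S,2S,4aS,8S,8aR)-2-[(2E)-but-2-en-2-yl]-3,8-dimethyl-7-oxo-1,2,4a,5,6,7,8,8a-octahydronaphthalen-1-yl]penta-2,4-dienoate | C/C=C(\C)[C@H]1C(C)=C[C@H]2CCC(=O)[C@@H](C)[C@H]2[C@@H]1/C=C/C=C/C(=O)OCC
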